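The data are calculated for an exercise, noise included.

If two nucleophiles draw on one intermediate, set the clock aside and look for what stays constant between them. Here the charges of starting material and first nucleophile stay the same while the second nucleophile climbs from flask to flask.

| flask | starting material | first nucleophile | second nucleophile | remark | time |
|---|---|---|---|---|---|
| south | 27 mM | 32.4 mM | 13 mM | run made earlier |  |
| south-west | 27 mM | 32.4 mM | 170 mM | run made earlier |  |
| summer | 27 mM | 32.4 mM | 15.0 mM |  | 30 d |
| winter | 27 mM | 32.4 mM | 25.0 mM |  | 30 d |
| midnight | 27 mM | 32.4 mM | 50.0 mM |  | 30 d |
| spring | 27 mM | 32.4 mM | 100 mM |  | 30 d |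
| dusk | 27 mM | 32.4 mM | 200 mM |  | 30 d |

1. share of target in all that became target or other capture product or side product for summer, winter, midnight, spring, dusk, in this order
2. the shape of the row from first to last (rises all the way / falls all the way / rises, then falls / falls, then rises / hardly changes)

- south (time / d: target / %, other capture product / %, side product / %): 1.67: 26.4, 3.1, 0.5; 3.00: 44.0, 5.3, 2.4; 5.00: 59.1, 5.2, 2.0; 8.00: 71.5, 8.8, 3.4; 12.0: 80.0, 13.1, 5.8; 20.0: 82.9, 12.2, 4.0
- south-west (time / d: target / %, other capture product / %, side product / %): 4.00: 24.5, 35.7, 0.7; 8.00: 34.7, 49.6, 2.8; 10.0: 36.4, 53.6, 2.7; 15.0: 38.5, 58.6, 1.2; 20.0: 39.9, 58.8, 2.4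

(each reading ± 1 percentage point)

- percent here means starting material units held: one side product counts as two
- reactions considered so far: second nucleophile <-> dormant form; starting material -> intermediate; second nucleophile + intermediate -> other capture product; starting material + intermediate -> side product; first nucleophile + intermediate -> target
- "hardly changes" means that all values lie within two and a half points (for a concentration: within two and a half percent of the largest)

Read the last row of each table. In the south run the three products hold 99.1 % of the charge at 20.0 d, and in the south-west run 101 % at 20.0 d, so take the starting material as consumed by 30 d.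

Now let B be the first nucleophile left and D the second nucleophile not yet captured, dormant form included. Each portion of intermediate divides as r·B to D, so ln(B over its charge) equals r times ln(D over its charge). The target column gives B and the other capture column gives D. The south run reads 4.02; the south-west run, with 13.1 times the charge of second nucleophile, reads 4.12, close to it. Take 4.07 as r, an apparent selectivity factor: the pull of the first nucleophile on the intermediate over that of the second, reckoned on D with the dormant form counted in it.

Reckon midnight with it. At the charges the target takes r·B/(r·B+D), or 72.5 %. Repeat with B and D at half of that consumption, which gives 66.5 %. Then remove the side product, reading 3.20 % as the mean of the two last rows, and commit to 64.4 %. The same steps, with the south reading of side product for summer and the south-west reading for dusk, give 82.4 % and 35.6 %, so expect a row that falls.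

The forecast gives 82.4 %, 76.1 %, 64.6 %, 50.4 % and 36 %, a row that falls all the way, “falling steadily”.

The flasks give 82.8 %, 76.6 %, 65.4 %, 51.3 % and 36.5 %: the row falls all the way.

    second nucleophile ⇌ dormant form (K = 0.452, k = 7.48 × 10⁻⁶ /s)
    starting material → intermediate (k = 2.81 × 10⁻⁶ /s)
    second nucleophile + intermediate → other capture product (k = 8.05 × 10⁻⁴ /M/s)
    starting material + intermediate → side product (k = 9.61 × 10⁻⁵ /M/s)
    first nucleophile + intermediate → target (k = 0.00237 /M/s)

In summer the forward step into the dormant form has a half-life of 1.1 d, shorter than the 2.9 d of starting material going to intermediate. Dormant form over free second nucleophile stands at 0.452 at the end of midnight and at 0.452 at the end of dusk. Put the end of midnight into r: 46 % of the first nucleophile left and 31.8 % of other capture product give 4.17. The end of dusk, with 70 % and 62.1 %, gives 4.13.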